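**Retrosynthetic overview**
1. Feature: ring B carries ring B' at C5, between C4–O (to ring C) and C6–OH, and C2'–OH of ring B' faces C6–OH across the axis. These two oxygens are joined through a di-tert-butylsilylene bridge, so the C5(B)–C1'(B') bond with its four ortho heteroatoms is formed intramolecularly by C–H arylation.
2. Ring B enters as a 4-fluorobenzaldehyde. The C4 fluorine acidifies C5–H and later leaves in the SNAr with the ring C phenol. The C1 formyl group activates that SNAr and then becomes the C1 oxygen (Dakin).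
3. The unbridged, methylated biaryl fluoroaldehyde is used three times: as rings B/B', and, after F→OMe exchange and Dakin oxidation, as the phenol that supplies rings E/E' and F/F'.
4. Ether bonds in forward order: E–O–D and F–O–D (double SNAr on 2,6-difluoro-4-methoxybenzaldehyde), D–O–C and C–O–B (SNAr, each followed by Dakin), B–O–A (Ullmann), then cleavage of 22 methyl ethers.
5. Ring formation: all nine benzene rings are bought. The only ring closed is the temporary seven-membered dioxasilepine (step 4), which is opened again in step 5.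

Key step: step 4

Remark on the chemistry: the target has no stereocentre, and none of its three biaryl axes is stereogenic because each carries a symmetrical 2,4,6-trihydroxyphenyl ring; the two intermediates in which ring B' is temporarily unsymmetrical are carried as racemates.
Abbreviation: ArE = 2,4,6-trimethoxy-3-(2,4,6-trimethoxyphenyl)phenyl, the permethylated ring E/E' (identical to F/F') unit. Ring B locants: C1 (O to ring A), C2 (OH), C3 (H), C4 (O to ring C), C5 (ring B'), C6 (OH).

**Step 1**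
Reactants: 1 4-fluoro-2,6-dimethoxybenzaldehyde
Product: 2 4-fluoro-2-hydroxy-6-methoxybenzaldehyde
Conditions: BCl3 (1.1 equiv), CH2Cl2, −78 → 0 °C; then H2O
Reagents that add atoms: none
Why: Chelation-controlled Lewis-acid ether cleavage: BCl3 binds the formyl oxygen and one of the two equivalent ortho methoxy oxygens in a six-membered chelate, chloride removes only that methyl group, and the resulting boron phenoxide resists a second cleavage at this temperature.

**Step 2**
Reactants: 3 3,5-dimethoxyphenol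
Product: 4 2-bromo-3,5-dimethoxyphenol
Conditions: NBS (1.0 equiv), CH2Cl2, −78 → 0 °C
Reagents that add atoms: N-bromosuccinimide, O=C1CCC(=O)N1Br
Why: Electrophilic aromatic bromination: in a non-polar solvent the phenol hydrogen-bonds NBS, which delivers bromine to one of the two equivalent positions ortho to OH rather than to the more crowded C4 between two methoxy groups, and one equivalent at low temperature limits dibromination.

**Step 3**
Reactants: 4 2-bromo-3,5-dimethoxyphenol; 5 di-tert-butylsilyl bis(trifluoromethanesulfonate); 2 4-fluoro-2-hydroxy-6-methoxybenzaldehyde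
Product: 7 di-tert-butyl(2-bromo-3,5-dimethoxyphenoxy)(5-fluoro-2-formyl-3-methoxyphenoxy)silane, via silyl triflate 6 (not isolated)
Conditions: 4, 5 (1.05 equiv), 2,6-lutidine, CH2Cl2, −78 → 0 °C; then 2, Et3N, DMAP (cat.), 0 °C → rt
Reagents that add atoms: none
Why: Stepwise silyl ether formation (substitution at silicon): the first triflate of 5 leaves far faster than the second one at the crowded di-tert-butylsilicon centre, so the mixed bis(aryloxy)silane should form with little symmetrical product, and the non-enolisable aldehyde is inert.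

**Step 4**
Reactants: 7 di-tert-butyl(2-bromo-3,5-dimethoxyphenoxy)(5-fluoro-2-formyl-3-methoxyphenoxy)silane
Product: 8 6,6-di-tert-butyl-1-fluoro-3,9,11-trimethoxydibenzo[d,f][1,3,2]dioxasilepine-4-carbaldehyde
Conditions: Pd(OAc)2 (10 mol %), PCy3·HBF4 (20 mol %), Cs2CO3 (2 equiv), PivOH (30 mol %), 4 Å MS, toluene, 110 °C, Ar
Reagents that add atoms: none
Why: Zerovalent palladium (from Pd(OAc)2 and PCy3) inserts into the C–Br bond of ring B', pivalate replaces bromide, and carboxylate-assisted concerted metalation–deprotonation of C5–H of ring B gives an eight-membered diarylpalladium ring whose reductive elimination forms C5(B)–C1'(B'). The closest known reaction type is the palladium-catalysed intramolecular direct C–H arylation of silicon-tethered bis(aryloxy)silanes, which gives dibenzodioxasilepines as masked unsymmetrical 2,2'-biphenols. The seven-membered 1,3,2-dioxasilepine closes by this C(sp2)–C(sp2) reductive elimination, that is by contraction of the eight-membered palladacycle, and the two tert-butyl groups on silicon push the two aryloxy arms toward each other. No stereocentre is formed, and the new axis is stereogenic only while ring B' is unsymmetrical, so it is carried as a racemate. The step needs site selectivity for C5–H over C3–H and over the formyl C–H: only C5–H lies ortho to the bridging oxygen and within reach of the tethered arylpalladium, it is the most acidic ring C–H because fluorine and oxygen flank it, C3–H is para to the bridge, and attack on the formyl C–H would need a less favourable nine-membered palladacycle. The tether also offsets the crowding of four ortho heteroatom substituents and stops the reaction after one arylation.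

**Step 5**
Reactants: 8 the silicon-bridged biaryl fluoroaldehyde
Product: 9 4-fluoro-2-hydroxy-3-(2-hydroxy-4,6-dimethoxyphenyl)-6-methoxybenzaldehyde
Conditions: HF·pyridine, THF, 0 °C → rt; pH 7 buffer work-up
Reagents that add atoms: none
Why: Fluoride-driven Si–O cleavage (two strong Si–F bonds form), run in the acidic HF–pyridine medium so that both phenols stay protonated and the C2' oxygen cannot displace the neighbouring activated fluoride to give a dibenzofuran.

**Step 6**
Reactants: 9 the biaryl diol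
Product: 10 4-fluoro-2,6-dimethoxy-3-(2,4,6-trimethoxyphenyl)benzaldehyde
Conditions: MeI (large excess), K2CO3, DMF, 0 °C → rt
Reagents that add atoms: iodomethane, CI
Why: Williamson ether synthesis: with excess MeI at or below room temperature the electron-rich C2' phenoxide should be capped much faster than it can attack C4–F through a strained, planarised transition state, and the chelated C6–OH, which has no such side path, follows more slowly.

**Step 7**
Reactants: 10 4-fluoro-2,6-dimethoxy-3-(2,4,6-trimethoxyphenyl)benzaldehyde (the share meant for rings E/E' and F/F')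
Product: 11 2,4,6-trimethoxy-3-(2,4,6-trimethoxyphenyl)benzaldehyde
Conditions: NaOMe (3 equiv), MeOH–DMF, 80 °C
Reagents that add atoms: sodium methoxide, C[O-].[Na+]
Why: SNAr (addition–elimination): the small methoxide attacks C4 para to the formyl group and fluoride leaves from the Meisenheimer adduct, which gives the mono-formylated hexamethoxybiphenyl without any need to desymmetrise a symmetrical biaryl.

**Step 8**
Reactants: 11 2,4,6-trimethoxy-3-(2,4,6-trimethoxyphenyl)benzaldehyde
Product: 13 2,4,6-trimethoxy-3-(2,4,6-trimethoxyphenyl)phenol (ArE–OH), via aryl formate 12 (not isolated)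
Conditions: mCPBA, CH2Cl2, 0 °C → rt; aqueous wash; then K2CO3 (cat.), degassed MeOH, rt
Reagents that add atoms: 3-chloroperoxybenzoic acid, OOC(=O)c1cccc(Cl)c1
Why: Baeyer–Villiger (Dakin-type) oxidation: in the Criegee adduct the aryl group with three ortho/para oxygen donors migrates in preference to hydride, and mild methanolysis frees the phenol from the formate.

**Step 9**
Reactants: 13 ArE–OH (2.3 equiv); 14 2,6-difluoro-4-methoxybenzaldehyde
Product: 16 4-methoxy-2,6-bis(ArE-oxy)benzaldehyde (ring D aldehyde), via monoether 15 (not isolated)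
Conditions: Cs2CO3, DMA, 130 °C, Ar
Reagents that add atoms: none
Why: Twofold SNAr: both fluorides are ortho to the formyl group, which takes up the charge of each Meisenheimer adduct, while the C4 methoxy group is meta to both reacting carbons, and the slower second substitution is driven by excess caesium phenoxide and heat.

**Step 10**
Reactants: 16 ring D aldehyde
Product: 18 4-methoxy-2,6-bis(ArE-oxy)phenol (ring D phenol), via aryl formate 17 (not isolated)
Conditions: mCPBA, CH2Cl2, 0 °C → rt; aqueous wash; then K2CO3 (cat.), degassed MeOH, rt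
Reagents that add atoms: 3-chloroperoxybenzoic acid, OOC(=O)c1cccc(Cl)c1
Why: Baeyer–Villiger (Dakin-type) oxidation as in step 8: ring D carries three oxygen donors ortho and para to the migrating carbon, and the methyl and diaryl ethers are inert to the peracid at this temperature.

**Step 11**
Reactants: 18 ring D phenol; 1 4-fluoro-2,6-dimethoxybenzaldehyde (1.5 equiv)
Product: 19 2,6-dimethoxy-4-[4-methoxy-2,6-bis(ArE-oxy)phenoxy]benzaldehyde (ring C aldehyde)
Conditions: Cs2CO3, DMSO, 110 °C, Ar
Reagents that add atoms: none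
Why: SNAr: C4–F of 1 is para to the formyl group and flanked only by hydrogen atoms, so even the phenoxide of 18, shielded by two aryloxy groups, should reach it.

**Step 12**
Reactants: 19 ring C aldehyde
Product: 21 2,6-dimethoxy-4-[4-methoxy-2,6-bis(ArE-oxy)phenoxy]phenol (ring C phenol), via aryl formate 20 (not isolated)
Conditions: mCPBA, CH2Cl2, 0 °C → rt; aqueous wash; then K2CO3 (cat.), degassed MeOH, rt
Reagents that add atoms: 3-chloroperoxybenzoic acid, OOC(=O)c1cccc(Cl)c1
Why: Baeyer–Villiger (Dakin-type) oxidation of a 2,4,6-trioxygenated benzaldehyde, in which aryl migration is strongly favoured, followed by formate methanolysis.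

**Step 13**
Reactants: 21 ring C phenol; 10 4-fluoro-2,6-dimethoxy-3-(2,4,6-trimethoxyphenyl)benzaldehyde (2 equiv)
Product: 22 4-{2,6-dimethoxy-4-[4-methoxy-2,6-bis(ArE-oxy)phenoxy]phenoxy}-2,6-dimethoxy-3-(2,4,6-trimethoxyphenyl)benzaldehyde (ring B aldehyde)
Conditions: Cs2CO3, 4 Å MS, DMSO, 120 °C, Ar
Reagents that add atoms: none
Why: SNAr: the fluoride at C4 of ring B is para to the formyl group, no other aldehyde-activated ether is present that could scramble, and the poorly solvated caesium phenoxide in DMSO with excess recoverable 10 should overcome the crowding next to ring B'.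

**Step 14**
Reactants: 22 ring B aldehyde
Product: 24 4-{2,6-dimethoxy-4-[4-methoxy-2,6-bis(ArE-oxy)phenoxy]phenoxy}-2,6-dimethoxy-3-(2,4,6-trimethoxyphenyl)phenol (ring B phenol), via aryl formate 23 (not isolated)
Conditions: mCPBA, CH2Cl2, 0 °C → rt; aqueous wash; then K2CO3 (cat.), degassed MeOH, rt
Reagents that add atoms: 3-chloroperoxybenzoic acid, OOC(=O)c1cccc(Cl)c1
Why: Baeyer–Villiger (Dakin-type) oxidation turns the formyl carbon at C1 of ring B into the C1 oxygen, because the ring with oxygen donors at C2, C4 and C6 migrates in preference to hydride.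

**Step 15**
Reactants: 24 ring B phenol; 25 1-iodo-3,5-dimethoxybenzene (2 equiv)
Product: 26 docosa-O-methyl ether of the target (24 with a 3,5-dimethoxyphenyl group, ring A, on the C1 oxygen of ring B)
Conditions: CuI (20 mol %), picolinic acid (40 mol %), K3PO4, DMSO, 100 °C, Ar
Reagents that add atoms: none
Why: Ullmann diaryl ether synthesis: the picolinate-ligated copper phenoxide of 24 couples with the unhindered aryl iodide 25, and this ligand system is known to accept phenols with two ortho substituents.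

**Step 16**
Reactants: 26 docosa-O-methyl ether
Product: 27 target CNP0117322.0
Conditions: BBr3 (about 3 equiv per OMe), CH2Cl2, −78 °C → rt; then ice–water; EtOAc extraction, Sephadex LH-20 under Ar
Reagents that add atoms: none
Why: Lewis-acid ether cleavage: BBr3 binds each methoxy oxygen and bromide removes the methyl group by SN2, whereas the diaryl ether C(sp2)–O bonds and the biaryl bonds offer no such path, so hydrolysis of the aryl borates should free all 22 phenols.

**Compound list**
1 | 4-fluoro-2,6-dimethoxybenzaldehyde | COc1cc(F)cc(OC)c1C=O | starting material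
2 | 4-fluoro-2-hydroxy-6-methoxybenzaldehyde | O=Cc1c(O)cc(F)cc1OC | intermediate
3 | 3,5-dimethoxyphenol | COc1cc(O)cc(OC)c1 | starting material
4 | 2-bromo-3,5-dimethoxyphenol | COc1cc(O)c(Br)c(OC)c1 | intermediate
5 | di-tert-butylsilyl bis(trifluoromethanesulfonate) | CC(C)(C)[Si](OS(=O)(=O)C(F)(F)F)(OS(=O)(=O)C(F)(F)F)C(C)(C)C | starting material
6 | (2-bromo-3,5-dimethoxyphenoxy)di-tert-butylsilyl trifluoromethanesulfonate | COc1cc(OC)c(Br)c(O[Si](C(C)(C)C)(C(C)(C)C)OS(=O)(=O)C(F)(F)F)c1 | intermediate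
7 | di-tert-butyl(2-bromo-3,5-dimethoxyphenoxy)(5-fluoro-2-formyl-3-methoxyphenoxy)silane | O=Cc1c(OC)cc(F)cc1O[Si](C(C)(C)C)(C(C)(C)C)Oc1cc(OC)cc(OC)c1Br | intermediate
8 | 6,6-di-tert-butyl-1-fluoro-3,9,11-trimethoxydibenzo[d,f][1,3,2]dioxasilepine-4-carbaldehyde | O=Cc1c(OC)cc(F)c2c1O[Si](C(C)(C)C)(C(C)(C)C)Oc1cc(OC)cc(OC)c1-2 | intermediate
9 | 4-fluoro-2-hydroxy-3-(2-hydroxy-4,6-dimethoxyphenyl)-6-methoxybenzaldehyde | O=Cc1c(OC)cc(F)c(-c2c(O)cc(OC)cc2OC)c1O | intermediate
10 | 4-fluoro-2,6-dimethoxy-3-(2,4,6-trimethoxyphenyl)benzaldehyde | O=Cc1c(OC)cc(F)c(-c2c(OC)cc(OC)cc2OC)c1OC | intermediate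
11 | 2,4,6-trimethoxy-3-(2,4,6-trimethoxyphenyl)benzaldehyde | O=Cc1c(OC)cc(OC)c(-c2c(OC)cc(OC)cc2OC)c1OC | intermediate
12 | 2,4,6-trimethoxy-3-(2,4,6-trimethoxyphenyl)phenyl formate | O=COc1c(OC)cc(OC)c(-c2c(OC)cc(OC)cc2OC)c1OC | intermediate
13 | 2,4,6-trimethoxy-3-(2,4,6-trimethoxyphenyl)phenol (ArE–OH) | Oc1c(OC)cc(OC)c(-c2c(OC)cc(OC)cc2OC)c1OC | intermediate
14 | 2,6-difluoro-4-methoxybenzaldehyde | COc1cc(F)c(C=O)c(F)c1 | starting material
15 | 2-fluoro-4-methoxy-6-(ArE-oxy)benzaldehyde | COc1cc(F)c(C=O)c(Oc2c(OC)cc(OC)c(-c3c(OC)cc(OC)cc3OC)c2OC)c1 | intermediate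
16 | 4-methoxy-2,6-bis(ArE-oxy)benzaldehyde | COc1cc(Oc2c(OC)cc(OC)c(-c3c(OC)cc(OC)cc3OC)c2OC)c(C=O)c(Oc2c(OC)cc(OC)c(-c3c(OC)cc(OC)cc3OC)c2OC)c1 | intermediate
17 | 4-methoxy-2,6-bis(ArE-oxy)phenyl formate | COc1cc(Oc2c(OC)cc(OC)c(-c3c(OC)cc(OC)cc3OC)c2OC)c(OC=O)c(Oc2c(OC)cc(OC)c(-c3c(OC)cc(OC)cc3OC)c2OC)c1 | intermediate
18 | 4-methoxy-2,6-bis(ArE-oxy)phenol | COc1cc(Oc2c(OC)cc(OC)c(-c3c(OC)cc(OC)cc3OC)c2OC)c(O)c(Oc2c(OC)cc(OC)c(-c3c(OC)cc(OC)cc3OC)c2OC)c1 | intermediate
19 | 2,6-dimethoxy-4-[4-methoxy-2,6-bis(ArE-oxy)phenoxy]benzaldehyde | O=Cc1c(OC)cc(Oc2c(Oc3c(OC)cc(OC)c(-c4c(OC)cc(OC)cc4OC)c3OC)cc(OC)cc2Oc2c(OC)cc(OC)c(-c3c(OC)cc(OC)cc3OC)c2OC)cc1OC | intermediate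
20 | 2,6-dimethoxy-4-[4-methoxy-2,6-bis(ArE-oxy)phenoxy]phenyl formate | O=COc1c(OC)cc(Oc2c(Oc3c(OC)cc(OC)c(-c4c(OC)cc(OC)cc4OC)c3OC)cc(OC)cc2Oc2c(OC)cc(OC)c(-c3c(OC)cc(OC)cc3OC)c2OC)cc1OC | intermediate
21 | 2,6-dimethoxy-4-[4-methoxy-2,6-bis(ArE-oxy)phenoxy]phenol | Oc1c(OC)cc(Oc2c(Oc3c(OC)cc(OC)c(-c4c(OC)cc(OC)cc4OC)c3OC)cc(OC)cc2Oc2c(OC)cc(OC)c(-c3c(OC)cc(OC)cc3OC)c2OC)cc1OC | intermediate
22 | ring B aldehyde: 4-{2,6-dimethoxy-4-[4-methoxy-2,6-bis(ArE-oxy)phenoxy]phenoxy}-2,6-dimethoxy-3-(2,4,6-trimethoxyphenyl)benzaldehyde | O=Cc1c(OC)cc(Oc2c(OC)cc(Oc3c(Oc4c(OC)cc(OC)c(-c5c(OC)cc(OC)cc5OC)c4OC)cc(OC)cc3Oc3c(OC)cc(OC)c(-c4c(OC)cc(OC)cc4OC)c3OC)cc2OC)c(-c2c(OC)cc(OC)cc2OC)c1OC | intermediate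
23 | formate of the ring B phenol | O=COc1c(OC)cc(Oc2c(OC)cc(Oc3c(Oc4c(OC)cc(OC)c(-c5c(OC)cc(OC)cc5OC)c4OC)cc(OC)cc3Oc3c(OC)cc(OC)c(-c4c(OC)cc(OC)cc4OC)c3OC)cc2OC)c(-c2c(OC)cc(OC)cc2OC)c1OC | intermediate
24 | ring B phenol: 4-{2,6-dimethoxy-4-[4-methoxy-2,6-bis(ArE-oxy)phenoxy]phenoxy}-2,6-dimethoxy-3-(2,4,6-trimethoxyphenyl)phenol | Oc1c(OC)cc(Oc2c(OC)cc(Oc3c(Oc4c(OC)cc(OC)c(-c5c(OC)cc(OC)cc5OC)c4OC)cc(OC)cc3Oc3c(OC)cc(OC)c(-c4c(OC)cc(OC)cc4OC)c3OC)cc2OC)c(-c2c(OC)cc(OC)cc2OC)c1OC | intermediate
25 | 1-iodo-3,5-dimethoxybenzene | COc1cc(I)cc(OC)c1 | starting material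
26 | docosa-O-methyl ether of the target | COc1cc(OC)cc(Oc2c(OC)cc(Oc3c(OC)cc(Oc4c(Oc5c(OC)cc(OC)c(-c6c(OC)cc(OC)cc6OC)c5OC)cc(OC)cc4Oc4c(OC)cc(OC)c(-c5c(OC)cc(OC)cc5OC)c4OC)cc3OC)c(-c3c(OC)cc(OC)cc3OC)c2OC)c1 | intermediate
27 | CNP0117322.0 | Oc1cc(O)cc(Oc2c(O)cc(Oc3c(O)cc(Oc4c(Oc5c(O)cc(O)c(-c6c(O)cc(O)cc6O)c5O)cc(O)cc4Oc4c(O)cc(O)c(-c5c(O)cc(O)cc5O)c4O)cc3O)c(-c3c(O)cc(O)cc3O)c2O)c1 | target

**Total step count:** 16. **Longest linear sequence:** 15 steps (1, then 3 to 16; step 2 runs in parallel).

**Steps most likely to fail**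

**Step 4 (key step).** Three things may go wrong. Oxidative addition into the electron-rich, doubly ortho-substituted C–Br bond may be slow, so that protodebromination takes over. The silicon bridge may be lost to carbonate or pivalate at 110 °C. Palladium may attack the formyl C–H.

The fallback replaces the tethered C–H arylation by an intermolecular Suzuki–Miyaura coupling. It sets out from 1. NBS in MeCN at rt brominates one of the two equivalent positions ortho to fluorine and gives 3-bromo-4-fluoro-2,6-dimethoxybenzaldehyde F1. Coupling of F1 with commercial 2,4,6-trimethoxyphenylboronic acid (Pd2(dba)3, SPhos, K3PO4, toluene, 100 °C) comes back to the route at 10.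

**Step 13.** The phenoxide of 21, flanked by two methoxy groups, must approach C4 of 10 over a face covered by an ortho methoxy group of the perpendicular ring B'. Addition may become so slow that decay of the phenoxide or hydrolysis of the fluoride wins at the temperature needed.

The fallback makes the ether before the axis. It sets out from 21 and 1.
- SNAr on the unhindered fluoride (Cs2CO3, DMSO, 100 °C) gives the ring B aldehyde lacking ring B' F2.
- BCl3 (CH2Cl2, −78 °C) removes one of the two equivalent methyl groups ortho to the formyl group and gives the salicylaldehyde F3.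
- Silyl triflate 6, made from 4 and 5 as in step 3, with Et3N gives the silicon-bridged bromide F4.
- The catalyst system of step 4 arylates the C–H between the bridging oxygen and the ring C oxygen and gives the dioxasilepine F5.
- HF·pyridine gives the biaryl diol F6.
- MeI with K2CO3 comes back to the route at 22.

**Step 15.** Formation of the copper phenoxide may be hampered by the two ortho methoxy groups. The very electron-rich phenoxide may also be oxidised in the presence of copper before it couples.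

The fallback is copper-free. It sets out from 24 and 1. SNAr (Cs2CO3, DMSO, 110 °C) gives the ring A aldehyde F7, in which ring A still carries a formyl group between its two methoxy groups. Tsuji–Wilkinson decarbonylation ([Rh(cod)Cl]2, dppp, diglyme, 160 °C) removes that group and comes back to the route at 26.

**Further compounds**
F1 | step 4 | 3-bromo-4-fluoro-2,6-dimethoxybenzaldehyde | O=Cc1c(OC)cc(F)c(Br)c1OC
F2 | step 13 | ring B aldehyde lacking ring B': 4-{2,6-dimethoxy-4-[4-methoxy-2,6-bis(ArE-oxy)phenoxy]phenoxy}-2,6-dimethoxybenzaldehyde | O=Cc1c(OC)cc(Oc2c(OC)cc(Oc3c(Oc4c(OC)cc(OC)c(-c5c(OC)cc(OC)cc5OC)c4OC)cc(OC)cc3Oc3c(OC)cc(OC)c(-c4c(OC)cc(OC)cc4OC)c3OC)cc2OC)cc1OC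
F3 | step 13 | salicylaldehyde: 2-hydroxy-6-methoxy analogue of F2 | O=Cc1c(O)cc(Oc2c(OC)cc(Oc3c(Oc4c(OC)cc(OC)c(-c5c(OC)cc(OC)cc5OC)c4OC)cc(OC)cc3Oc3c(OC)cc(OC)c(-c4c(OC)cc(OC)cc4OC)c3OC)cc2OC)cc1OC
F4 | step 13 | silicon-bridged bromide: di-tert-butylsilylene bis(aryl ether) of F3 and 4 | O=Cc1c(OC)cc(Oc2c(OC)cc(Oc3c(Oc4c(OC)cc(OC)c(-c5c(OC)cc(OC)cc5OC)c4OC)cc(OC)cc3Oc3c(OC)cc(OC)c(-c4c(OC)cc(OC)cc4OC)c3OC)cc2OC)cc1O[Si](C(C)(C)C)(C(C)(C)C)Oc1cc(OC)cc(OC)c1Br
F5 | step 13 | dioxasilepine: analogue of 8 with the ring C oxygen in place of fluorine | O=Cc1c(OC)cc(Oc2c(OC)cc(Oc3c(Oc4c(OC)cc(OC)c(-c5c(OC)cc(OC)cc5OC)c4OC)cc(OC)cc3Oc3c(OC)cc(OC)c(-c4c(OC)cc(OC)cc4OC)c3OC)cc2OC)c2c1O[Si](C(C)(C)C)(C(C)(C)C)Oc1cc(OC)cc(OC)c1-2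
F6 | step 13 | biaryl diol: analogue of 22 with free C6–OH (ring B) and C2'–OH (ring B') | O=Cc1c(OC)cc(Oc2c(OC)cc(Oc3c(Oc4c(OC)cc(OC)c(-c5c(OC)cc(OC)cc5OC)c4OC)cc(OC)cc3Oc3c(OC)cc(OC)c(-c4c(OC)cc(OC)cc4OC)c3OC)cc2OC)c(-c2c(O)cc(OC)cc2OC)c1O
F7 | step 15 | ring A aldehyde: 26 with a formyl group at C4 of ring A, between its two methoxy groups | O=Cc1c(OC)cc(Oc2c(OC)cc(Oc3c(OC)cc(Oc4c(Oc5c(OC)cc(OC)c(-c6c(OC)cc(OC)cc6OC)c5OC)cc(OC)cc4Oc4c(OC)cc(OC)c(-c5c(OC)cc(OC)cc5OC)c4OC)cc3OC)c(-c3c(OC)cc(OC)cc3OC)c2OC)cc1OC
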